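**Retrosynthetic overview**
- The C3–Br bond is cut last: the target comes from 5,6-dibromo-1-methylindole by electrophilic bromination at C3, and that indole from its cis-3a,7a-dihydro form by dehydrogenation.
- Key disconnection: C3a–C4 and C7–C7a. The route rests on the benzo-ring fragment C4–C5(Br)–C6(Br)–C7, a symmetric four-carbon dibromodiene unit, fused to C3a–C7a, which is the C3=C2 bond of a pyrrole.
- That unit is delivered by 3,4-dibromothiophene 1,1-dioxide as the 4π partner across C2=C3 of 1-methylpyrrole, with loss of SO2; the diene comes from 3,4-dibromothiophene by S-oxidation.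
- Ring order: the pyrrole ring is bought; the six-membered carbocycle is closed in the key step, then aromatised; bromine at C3 goes on last.

Key step: step 2

Remark: the target has no stereocentre and is achiral, so "single enantiomer" makes no demand on the route; the two stereocentres formed in the key step are racemic and are erased on aromatisation.

**Step 1**
Reactants: 1 3,4-dibromothiophene
Product: 3 3,4-dibromothiophene 1,1-dioxide, via 3,4-dibromothiophene 1-oxide 2 (not isolated)
Conditions: TFAA, H2O2 (50% aq.), MeCN/CH2Cl2, 0 °C → rt
Reagents that add atoms: trifluoroperacetic acid, O=C(OO)C(F)(F)F, made in the flask from hydrogen peroxide, OO, and trifluoroacetic anhydride, O=C(OC(=O)C(F)(F)F)C(F)(F)F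
Why: Electrophilic oxygen transfer from trifluoroperacetic acid to sulfur is the established oxidation of electron-poor thiophenes to their 1,1-dioxides; the non-aromatic S-oxide 2 should be oxidised faster than 1 and so should not accumulate, and no stereocentre is formed.

**Step 2**
Reactants: 3 3,4-dibromothiophene 1,1-dioxide; 4 1-methyl-1H-pyrrole (large excess)
Product: 6 rac-cis-5,6-dibromo-1-methyl-3a,7a-dihydro-1H-indole, via bridged sulfone cycloadduct 5 (not isolated)
Conditions: 4 (15 equiv), PhMe, 70 °C, slow addition of 3, Ar sparge, dark; excess 4 removed in vacuo, crude 6 kept cold under Ar and used at once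
Reagents that add atoms: none
Why: Proposed new method: the sulfonyl group and the two bromines lower the LUMO of the s-cis-locked diene of 3 and the enamine-like C2=C3 bond of 4 supplies the HOMO, so an inverse-electron-demand [4+2] cycloaddition (concerted and asynchronous, or through a zwitterion that collapses by ring closure) should give the 7-thiabicyclo[2.2.1]heptene dioxide 5, which loses SO2 by retro-cheletropic extrusion; the closest known reaction type is the benzannulation of halogenated thiophene 1,1-dioxides with electron-rich π bonds such as enol ethers, enamines and cycloalkenes, and a simple pyrrole as the 2π partner is the untested part. The six-membered carbocycle is closed by this intermolecular cycloaddition, which forms C3a–C4 and C7–C7a suprafacially on both partners, and the extrusion leaves it as a cyclohexa-1,3-diene. C3a and C7a are the only stereocentres that reach 6; their cis relationship follows from suprafacial addition to a ring cis-alkene, they form as a racemate and both are erased in step 3, so endo/exo selectivity in 5 has no consequence. Regiochemistry does not arise because the diene is C2v-symmetric, so either orientation places bromine at C5 and C6. The step needs a single addition of the pyrrole as a 2π component, in competition with dimerisation of 3, a second cycloaddition at the enamine bond of 6 and Michael-type substitution at pyrrole C2; slow addition of 3 to a large excess of 4 keeps the diene dilute and protects 6 statistically, and sweeping out SO2 prevents acid from building up around the acid-labile C7a–N bond.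

**Step 3**
Reactants: 6 rac-cis-5,6-dibromo-1-methyl-3a,7a-dihydro-1H-indole
Product: 7 5,6-dibromo-1-methyl-1H-indole
Conditions: DDQ (1.05 equiv), PhMe, 0 °C → rt; filter off the hydroquinone, wash with aq. NaHCO3
Reagents that add atoms: none
Why: Quinone dehydrogenation of a dihydroarene: hydride abstraction from the allylic, α-amino C7a–H and loss of the C3a proton should give the 10π indole, with the aryl bromides untouched and both stereocentres removed.

**Step 4**
Reactants: 7 5,6-dibromo-1-methyl-1H-indole
Product: 8 3,5,6-tribromo-1-methyl-1H-indole
Conditions: NBS (1.0 equiv), DMF, 0 °C, dark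
Reagents that add atoms: N-bromosuccinimide, O=C1CCC(=O)N1Br
Why: Electrophilic aromatic substitution at C3, the most nucleophilic position of an N-alkylindole; the N-methyl group rules out N-bromination, the two bromines deactivate the benzo ring, and one equivalent at low temperature should stop at the monobromide.

**Compound list**
1 | 3,4-dibromothiophene | Brc1cscc1Br | starting material
2 | 3,4-dibromothiophene 1-oxide | O=S1C=C(Br)C(Br)=C1 | intermediate (not isolated)
3 | 3,4-dibromothiophene 1,1-dioxide | O=S1(=O)C=C(Br)C(Br)=C1 | intermediate
4 | 1-methyl-1H-pyrrole | Cn1cccc1 | starting material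
5 | rac-5,6-dibromo-1-methyl-3a,4,7,7a-tetrahydro-4,7-epithio-1H-indole 8,8-dioxide (endo isomer drawn) | CN1C=C[C@H]2[C@@H]1[C@H]1C(Br)=C(Br)[C@@H]2S1(=O)=O | intermediate (not isolated)
6 | rac-cis-5,6-dibromo-1-methyl-3a,7a-dihydro-1H-indole | CN1C=C[C@@H]2C=C(Br)C(Br)=C[C@H]12 | intermediate
7 | 5,6-dibromo-1-methyl-1H-indole | Cn1ccc2cc(Br)c(Br)cc21 | intermediate
8 | 3,5,6-tribromo-1-methyl-1H-indole | Cn1cc(Br)c2cc(Br)c(Br)cc21 | target

**Total step count:** 4
**Longest linear sequence:** 4 steps (from 1)

**Steps most likely to fail**

1. Step 2 (Proposed new method). The cycloaddition costs the pyrrole its aromatic stabilisation and may be slow. Dimerisation of the diene, Michael-type substitution at pyrrole C2, a second cycloaddition on the enamine of the first adduct, or aromatisation by heterolysis of the C7a–N bond could then outrun it. The fallback uses known chemistry, sets out from 3 and comes back at 7. The aromatic partner is replaced by a non-aromatic enecarbamate, tert-butyl 2,3-dihydro-1H-pyrrole-1-carboxylate F1. This is the class of electron-rich alkene for which thiophene dioxide cycloaddition with SO2 extrusion is established, and its adduct has no enamine left for a second addition. Heating 3 with F1 in toluene should give, through the bridged sulfone rac-tert-butyl 5,6-dibromo-2,3,3a,4,7,7a-hexahydro-4,7-epithio-1H-indole-1-carboxylate 8,8-dioxide F2 (not isolated), rac-tert-butyl cis-5,6-dibromo-2,3,3a,7a-tetrahydro-1H-indole-1-carboxylate F3. DDQ should aromatise the carbocycle to tert-butyl 5,6-dibromoindoline-1-carboxylate F4. TFA in CH2Cl2 should remove the carbamate to give 5,6-dibromoindoline F5. MnO2 or DDQ should dehydrogenate the indoline to 5,6-dibromo-1H-indole F6, and NaH/MeI in DMF should methylate nitrogen to give 7.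

2. Step 3. The quinone may add to the nucleophilic enamine carbon C3, or acid from the hydroquinone may trigger aromatisation by C7a–N cleavage (ring opening) instead of loss of H2; the product indole may also be over-oxidised at C3. The fallback sets out from 6 and comes back at 8, bypassing 7. C3 is capped before any oxidant is added: NBS (1.0 equiv) with 2,6-lutidine in THF at −78 °C should brominate the enamine β-carbon to give rac-cis-3,5,6-tribromo-1-methyl-3a,7a-dihydro-1H-indole F7. This bromoenamine is less basic and less nucleophilic than 6. A heterogeneous, non-acidic oxidant (activated MnO2, CH2Cl2, rt) should then dehydrogenate it directly to 8.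

3. Step 1. The first oxygen transfer to the electron-poor sulfur may be slow, and the S-oxide may be lost to [4+2] self-dimerisation before the second oxidation. The fallback sets out from 1 and comes back at 3. The α positions are silylated first, which raises the electron density at sulfur and blocks dimerisation. LDA (2.2 equiv) and TMSCl in THF at −78 °C should give 3,4-dibromo-2,5-bis(trimethylsilyl)thiophene F8. mCPBA in CH2Cl2 should oxidise it to 3,4-dibromo-2,5-bis(trimethylsilyl)thiophene 1,1-dioxide F9. Fluoride-triggered protodesilylation of the α-silyl vinyl sulfone units (TBAF buffered with AcOH, THF, 0 °C) should then give 3.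

**Further compounds**
F1 | step 2 | tert-butyl 2,3-dihydro-1H-pyrrole-1-carboxylate (purchased) | CC(C)(C)OC(=O)N1CCC=C1
F2 | step 2 | rac-tert-butyl 5,6-dibromo-2,3,3a,4,7,7a-hexahydro-4,7-epithio-1H-indole-1-carboxylate 8,8-dioxide (endo isomer drawn, not isolated) | CC(C)(C)OC(=O)N1CC[C@H]2[C@@H]1[C@H]1C(Br)=C(Br)[C@@H]2S1(=O)=O
F3 | step 2 | rac-tert-butyl cis-5,6-dibromo-2,3,3a,7a-tetrahydro-1H-indole-1-carboxylate | CC(C)(C)OC(=O)N1CC[C@@H]2C=C(Br)C(Br)=C[C@H]12
F4 | step 2 | tert-butyl 5,6-dibromoindoline-1-carboxylate | CC(C)(C)OC(=O)N1CCc2cc(Br)c(Br)cc21
F5 | step 2 | 5,6-dibromoindoline | Brc1cc2c(cc1Br)NCC2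
F6 | step 2 | 5,6-dibromo-1H-indole | Brc1cc2cc[nH]c2cc1Br
F7 | step 3 | rac-cis-3,5,6-tribromo-1-methyl-3a,7a-dihydro-1H-indole | CN1C=C(Br)[C@@H]2C=C(Br)C(Br)=C[C@H]12
F8 | step 1 | 3,4-dibromo-2,5-bis(trimethylsilyl)thiophene | C[Si](C)(C)c1sc([Si](C)(C)C)c(Br)c1Br
F9 | step 1 | 3,4-dibromo-2,5-bis(trimethylsilyl)thiophene 1,1-dioxide | C[Si](C)(C)C1=C(Br)C(Br)=C([Si](C)(C)C)S1(=O)=O
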